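**Retrosynthetic overview**
1. Atom numbers follow the 1,5-diazocan-2-one ring: N1 (lactam N), C2 (C=O), C3, C4 (CHPh), N5 (NMe), C6, C7, C8. Late cuts at the benzamide N–CO bond, the N1–butyl bond (lactam N-alkylation, Gabriel amine) and N5–CH3 (Eschweiler–Clarke) lead back to (4S)-4-phenyl-1,5-diazocan-2-one.
2. Enabling feature: N1 and N5 face each other 1,5 across the eight-membered ring and C4 is β to the lactam carbonyl C2. A temporary N1–N5 bond therefore folds the ring into cis-fused 1,5-diazabicyclo[3.3.0]octan-2-one: ring A = pyrazolidin-3-one (N1, C2, C3, C4, N5), ring B = pyrazolidine (N5, C6, C7, C8, N1).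
3. This bicycle is the [3+2] adduct of the azomethine imine C6=N5(+)–N1(−) with ethylene (C7=C8). The ylide arises when N5 of an acyclic hydrazide closes onto C4 and condenses with formaldehyde (C6).
4. Key domino: (R)-β-mesyloxy hydrazide + formaldehyde + ethylene gives ring A first (N5–C4, SN2 with inversion, sets 4S), then ring B (C6–C7 and C8–N1) in the same operation. The eight-membered ring is uncovered last by hydrogenolysis of N1–N5.
5. C4 chirality comes from (3R)-3-hydroxy-3-phenylpropanoic acid; both ring nitrogens come from tert-butyl carbazate.

Key step: step 4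

Remark: (3R)-3-hydroxy-3-phenylpropanoic acid is taken as a purchasable, enantiopure starting material (it is also accessible by asymmetric hydrogenation of a benzoylacetate ester and saponification).

**Step 1**
Reactants: 1 (3R)-3-hydroxy-3-phenylpropanoic acid; 2 tert-butyl carbazate
Product: 3 tert-butyl 2-[(3R)-3-hydroxy-3-phenylpropanoyl]hydrazine-1-carboxylate
Conditions: EDC·HCl, HOBt, CH2Cl2, 0 → 25 °C
Reagents that add atoms: none
Why: Carbodiimide-mediated amide (hydrazide) coupling, in which the terminal NH2 of the carbazate is far more nucleophilic than the secondary benzylic hydroxyl, so the unprotected β-hydroxy acid should couple chemoselectively with the (R) centre untouched.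

**Step 2**
Reactants: 3 tert-butyl 2-[(3R)-3-hydroxy-3-phenylpropanoyl]hydrazine-1-carboxylate
Product: 4 tert-butyl 2-[(3R)-3-(methanesulfonyloxy)-3-phenylpropanoyl]hydrazine-1-carboxylate
Conditions: MsCl, Et3N, CH2Cl2, −20 °C
Reagents that add atoms: methanesulfonyl chloride, CS(=O)(=O)Cl
Why: O-Sulfonylation (mesylation) of the secondary alcohol leaves the C4–O bond intact and so proceeds with retention, both hydrazide nitrogens being acylated and poorly nucleophilic and the low temperature keeping β-elimination slow.

**Step 3**
Reactants: 4 tert-butyl 2-[(3R)-3-(methanesulfonyloxy)-3-phenylpropanoyl]hydrazine-1-carboxylate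
Product: 5 (3R)-3-(methanesulfonyloxy)-3-phenylpropanehydrazide trifluoroacetate
Conditions: TFA, CH2Cl2, 0 °C; cold evaporation, used crude
Reagents that add atoms: trifluoroacetic acid, OC(=O)C(F)(F)F
Why: Acidolytic cleavage of the tert-butyl carbamate in a non-nucleophilic acid leaves the terminal nitrogen protonated, so it cannot yet attack the mesylate, and no nucleophilic counter-ion is present that could invert C4.

**Step 4**
Reactants: 5 (3R)-3-(methanesulfonyloxy)-3-phenylpropanehydrazide trifluoroacetate
Product: 8 (4S)-4-phenyl-1,5-diazabicyclo[3.3.0]octan-2-one, via (5S)-5-phenylpyrazolidin-3-one 6 (not isolated), via azomethine imine 7 (not isolated)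
Conditions: i-Pr2NEt (2.2 equiv), (CH2O)n (1.5 equiv), ethylene (40 bar), MeCN, 20 °C, then 90 °C (autoclave)
Reagents that add atoms: formaldehyde (as paraformaldehyde), C=O; ethylene, C=C
Why: Once the salt is neutralised, the terminal hydrazide nitrogen N5 displaces the benzylic mesylate at C4 by intramolecular SN2, closing the pyrazolidinone ring (ring A) in the 5-exo-tet mode with inversion, so that the (R)-C4–O centre of 5 becomes the (S)-C4–N5 centre of 6; this stereospecific, substrate-controlled displacement is the only stereo-determining event of the route. On heating, depolymerised formaldehyde condenses with N5–H of 6 to the C-unsubstituted azomethine imine 7, whose C6 and N1 termini add to ethylene in a concerted, suprafacial [3+2] cycloaddition that forms C6–C7 and C8–N1 and closes the pyrazolidine ring (ring B). The closest known reaction types are the ring closure of β-leaving-group hydrazides to pyrazolidin-3-ones and the azomethine imine–alkene cycloaddition of 3-oxopyrazolidin-1-ium-2-ides generated in situ, here run as one domino; should the formaldehyde hydrazone form first, its N5 closes on C4 in the same 5-exo-tet mode and gives 7 directly. The step needs N5, not N1 or the carbonyl oxygen, to be alkylated and substitution to outrun β-elimination: N5 is the only basic, α-effect nitrogen, its attack passes through a five-membered transition state while N1 or O would have to close a four-membered ring, and the closure runs at 20 °C before paraformaldehyde depolymerises. Ethylene is symmetric, so neither regio- nor diastereoisomers can arise, the N–N ring fusion can only be cis, and the thermally reversible head-to-tail dimer of 7 acts as a reservoir that the pressurised dipolarophile drains.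

**Step 5**
Reactants: 8 (4S)-4-phenyl-1,5-diazabicyclo[3.3.0]octan-2-one
Product: 9 (4S)-4-phenyl-1,5-diazocan-2-one
Conditions: H2 (10 bar), activated sponge Ni, EtOH, 60 °C
Reagents that add atoms: none
Why: Hydrogenolysis of the hydrazide N–N bond, an established way to open 1,5-diazabicyclo[3.3.0]octan-2-ones to 1,5-diazocan-2-ones, should cleave the acyl-weakened N1–N5 bond while nickel, a poor catalyst for benzylic C–N hydrogenolysis, leaves C4–N5 and the (S) centre intact.

**Step 6**
Reactants: 9 (4S)-4-phenyl-1,5-diazocan-2-one
Product: 10 (4S)-5-methyl-4-phenyl-1,5-diazocan-2-one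
Conditions: 37% aq. CH2O, HCO2H, 90 °C
Reagents that add atoms: formaldehyde, C=O
Why: Eschweiler–Clarke reductive methylation, in which the N5 iminium ion is reduced by formate and the reaction stops at the tertiary amine, any transannular N1–CH2–N5 aminal reopening to the same iminium ion, the lactam nitrogen staying unmethylated and C4 not being involved.

**Step 7**
Reactants: 10 (4S)-5-methyl-4-phenyl-1,5-diazocan-2-one; 11 N-(4-bromobutyl)phthalimide
Product: 12 2-{4-[(4S)-5-methyl-2-oxo-4-phenyl-1,5-diazocan-1-yl]butyl}isoindoline-1,3-dione
Conditions: NaH (1.05 equiv), DMF, 0 °C; then 11, 0 → 25 °C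
Reagents that add atoms: none
Why: SN2 N-alkylation of the sodium lactamate, where one equivalent of base forms only the amidate, which is far more nucleophilic than the hindered tertiary N5 and leaves C3 unmetalated (no retro-aza-Michael opening), while the phthalimide keeps the chain nitrogen from cyclising onto its own bromide.

**Step 8**
Reactants: 12 2-{4-[(4S)-5-methyl-2-oxo-4-phenyl-1,5-diazocan-1-yl]butyl}isoindoline-1,3-dione
Product: 13 (4S)-1-(4-aminobutyl)-5-methyl-4-phenyl-1,5-diazocan-2-one
Conditions: N2H4·H2O, EtOH, 78 °C
Reagents that add atoms: none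
Why: Ing–Manske hydrazinolysis of the phthalimide (Gabriel amine synthesis) should release the primary amine, the medium-ring lactam and the tertiary amine being inert to hydrazine.

**Step 9**
Reactants: 13 (4S)-1-(4-aminobutyl)-5-methyl-4-phenyl-1,5-diazocan-2-one
Product: 14 N-{4-[(4S)-5-methyl-2-oxo-4-phenyl-1,5-diazocan-1-yl]butyl}benzamide (CNP0138586.1)
Conditions: BzCl, Et3N, CH2Cl2, 0 °C
Reagents that add atoms: benzoyl chloride, O=C(Cl)c1ccccc1
Why: N-Acylation of the only N–H amine with an acid chloride, the tertiary N5 and the lactam nitrogen being unable to acylate and no stereocentre being touched.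

**Compound list**
1 | (3R)-3-hydroxy-3-phenylpropanoic acid | OC(=O)C[C@@H](O)c1ccccc1 | starting material
2 | tert-butyl carbazate (tert-butyl hydrazinecarboxylate) | CC(C)(C)OC(=O)NN | starting material
3 | tert-butyl 2-[(3R)-3-hydroxy-3-phenylpropanoyl]hydrazine-1-carboxylate | CC(C)(C)OC(=O)NNC(=O)C[C@@H](O)c1ccccc1 | intermediate
4 | tert-butyl 2-[(3R)-3-(methanesulfonyloxy)-3-phenylpropanoyl]hydrazine-1-carboxylate | CC(C)(C)OC(=O)NNC(=O)C[C@@H](OS(C)(=O)=O)c1ccccc1 | intermediate
5 | (3R)-3-(methanesulfonyloxy)-3-phenylpropanehydrazide trifluoroacetate | [NH3+]NC(=O)C[C@@H](OS(C)(=O)=O)c1ccccc1.[O-]C(=O)C(F)(F)F | intermediate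
6 | (5S)-5-phenylpyrazolidin-3-one | O=C1C[C@H](NN1)c2ccccc2 | intermediate (not isolated)
7 | (5S)-1-methylidene-3-oxo-5-phenylpyrazolidin-1-ium-2-ide (azomethine imine) | C=[N+]1[N-]C(=O)C[C@H]1c2ccccc2 | intermediate (not isolated)
8 | (4S)-4-phenyl-1,5-diazabicyclo[3.3.0]octan-2-one | O=C1C[C@H](N2CCCN12)c3ccccc3 | intermediate
9 | (4S)-4-phenyl-1,5-diazocan-2-one | O=C1C[C@H](NCCCN1)c2ccccc2 | intermediate
10 | (4S)-5-methyl-4-phenyl-1,5-diazocan-2-one | O=C1C[C@H](N(C)CCCN1)c2ccccc2 | intermediate
11 | N-(4-bromobutyl)phthalimide | O=C1c2ccccc2C(=O)N1CCCCBr | starting material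
12 | 2-{4-[(4S)-5-methyl-2-oxo-4-phenyl-1,5-diazocan-1-yl]butyl}isoindoline-1,3-dione | O=C1C[C@H](N(C)CCCN1CCCCN3C(=O)c4ccccc4C3=O)c5ccccc5 | intermediate
13 | (4S)-1-(4-aminobutyl)-5-methyl-4-phenyl-1,5-diazocan-2-one | O=C1C[C@H](N(C)CCCN1CCCCN)c2ccccc2 | intermediate
14 | N-{4-[(4S)-5-methyl-2-oxo-4-phenyl-1,5-diazocan-1-yl]butyl}benzamide | CN1CCCN(CCCCNC(=O)c2ccccc2)C(=O)C[C@H]1c1ccccc1 | target

**Step count and risks**
Total step count: 9.
Longest linear sequence: 9 steps (1 → 3 → 4 → 5 → 8 → 9 → 10 → 12 → 13 → 14); 2 and 11 are bought.

The three steps most likely to fail: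

Step 4 (key step). With unactivated ethylene the cycloaddition may be slower than prototropic isomerisation of the transient azomethine imine (deprotonation at C4, loss of the stereocentre, aromatisation to a pyrazol-3-ol). Base-induced β-elimination of the mesylate followed by unselective re-addition of nitrogen could also erode the configuration. The fallback sets out from 5: only the ring closure is run (i-Pr2NEt, MeCN, 0 °C) and (5S)-5-phenylpyrazolidin-3-one 6 is isolated, where its enantiomeric purity can be raised by crystallisation. Ring B is then built by two N-alkylations instead of a cycloaddition (1,3-dibromopropane, K2CO3, DMF, 25 → 60 °C). The amine-type nitrogen reacts first to give (5S)-1-(3-bromopropyl)-5-phenylpyrazolidin-3-one F1, which closes at the hydrazide nitrogen (5-exo-tet) and comes back to the route at 8.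

Step 3. The benzylic mesylate may ionise or solvolyse in acid, or the concentrated salt may cyclise or eliminate in an uncontrolled way, with loss of the leaving group or of configurational purity. The fallback sets out from 4 and closes the ring before deprotection: K2CO3, MeCN, 0 → 25 °C lets the carbamate nitrogen displace the mesylate (5-exo-tet, inversion) to give tert-butyl (5S)-3-oxo-5-phenylpyrazolidine-1-carboxylate F2. TFA in CH2Cl2 then frees 6 as an isolated compound, where the fallback comes back to the route; 6 is carried on to 8 with paraformaldehyde and ethylene under the thermal conditions of step 4.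

Step 5. Hydrogenolysis of the hydrazide N–N bond on nickel may be sluggish. Under more forcing conditions, hydrogenolysis of the benzylic C4–N5 bond or dehydrogenation–rehydrogenation at C4 (epimerisation) may compete. The fallback sets out from 8 and activates the N–N bond by quaternisation: MeI, MeCN, 40 °C alkylates the amine-type N5 to give (4S)-5-methyl-2-oxo-4-phenyl-1-aza-5-azoniabicyclo[3.3.0]octane iodide F3 (either N5 epimer serves). Electron transfer (Zn dust, AcOH, 25 → 50 °C) then cleaves the hydrazinium N–N bond and comes back to the route at 10, so that steps 5 and 6 are replaced and the N-methyl group is brought in by the activating reagent.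

**Further compounds**
F1 | step 4 | (5S)-1-(3-bromopropyl)-5-phenylpyrazolidin-3-one | BrCCCN1NC(=O)C[C@H]1c2ccccc2
F2 | step 3 | tert-butyl (5S)-3-oxo-5-phenylpyrazolidine-1-carboxylate | CC(C)(C)OC(=O)N1NC(=O)C[C@H]1c2ccccc2
F3 | step 5 | (4S)-5-methyl-2-oxo-4-phenyl-1-aza-5-azoniabicyclo[3.3.0]octane iodide | C[N+]12CCCN1C(=O)C[C@H]2c3ccccc3.[I-]
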